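The easy step first: both earlier runs fed L evenly, so at any moment the fraction of the charge gone in is elapsed time over dosing time, and whatever of that is not product is L still in the flask.

| flask | L | J | remark | time |
|---|---|---|---|---|
| winter | 0.10 M (fed, over 2.5 min) | 15 mM (held) | run made earlier |  |
| dusk | 0.22 M (fed, over 2.5 min) | 15 mM (held) | run made earlier |  |
| Tuesday's | 0.15 M (fed, over 2.5 min) | 15 mM (held) |  | 2.5 min |
| Monday's | 0.15 M | 15 mM | everything together at the start | 0.60 min |

- winter (time / s: X / %): 10.0: 1.1; 15.0: 1.3; 25.0: 2.9; 50.0: 10.6; 90.0: 29.2
- dusk (time / s: X / %): 20.0: 2.5; 40.0: 7.7; 50.0: 9.6; 80.0: 23.3; 90.0: 29.0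

(readings scatter by 0.5 percentage points)

- in percentages every species weighs as the L in it: one Q counts as two
- at the start none of Z is dissolved
- steps under discussion: J <-> Z; L + Z -> X; L + X -> Q
- percentages count the whole charge, also what has not yet gone in

- which of the two ends with the higher amount of X, in percent of the L charged ("neither" if they lie within 2 percentage points) (Tuesday's / Monday's / neither)
- X at the end, in percent of the L charged, Tuesday's
- X at the end, in percent of the L charged, Monday's

We build a ladder of time scales from this. On the first rung stands the supply of Z. The dusk run carried 2.20 times the charge of the winter run, yet at 90.0 s they read 29.0% and 29.2% of X, a gap smaller than the scatter of 0.5 percentage points. So we treat Z as steady and L as pseudo-first-order, with one time constant at either charge.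

The next rung is that constant. Between 50.0 s and 90.0 s the two runs gain on average 19 points of X, while L in the flask stands near 27.1% of the charge, counting Q as nil. The lifetime of L, meaning L held divided by L converted per unit time, then reads 0.950 min.

Monday's flask, with all its L in at the start, stops at 0.60 min, sooner than one lifetime, so it is a plain decay caught early, with 53.2% of L left. Tuesday's feed lasts 2.63 lifetimes, so control passes from the reaction to the feed: its L climbs towards the balance of feed against loss, 38.0% of the charge, and ends at 35.3%.

On the last rung stands L + X -> Q, for which the readings give us no time. Counting all lost L as X, we reckon 64.7% for Tuesday's and 46.8% for Monday's.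

The forecast reads that “X formation looks first order in L” and says Tuesday's, with 61% and 41%, which is 3.7 points and 5.8 points below our figures.

The flasks give 62.3% for Tuesday's and 43.8% for Monday's, so Tuesday's ends higher, as forecast.

    J ⇌ Z, rate k1*(csat - [Z]) (kL = 116 min⁻¹)
    L + Z → X (k = 71.2 M⁻¹ min⁻¹)
    L + X → Q (k = 0.491 M⁻¹ min⁻¹)

Neither flask had finished, with L at 34.8% in Tuesday's and 54.8% in Monday's. Left ten times as long, they stand at 93.6% and 93.4% of X. Take Monday's flask left until 1.0 min: the same lifetime leaves 34.9% of L, and that flask holds 36%, with Q at 2.82% and X at 61.4%, against 62.3% in Tuesday's at 2.5 min.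

The numbers in the tables are calculated with made-up constants; the scatter is artificial.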